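**Plan**
- Retrosynthesis: remove the C4–C5 epoxide oxygen, cut the side-chain C=C (Wittig) and C1=CH2 (methylenation), then the ring bond C2–C3, then C1–C2 (sulfone acylation), C9–side chain (lactone alkylation), the lactone O–C10 bond and C8–C12 (Michael addition).
- Enabling feature: in the nine-membered ring, C2 sits between C1 (a ketone before methylenation) and the allylic C3 of the E C4=C5 alkene, so a C2 keto-sulfone carbanion can close the ring on a C3 allylic chloride.
- Forward: geraniol supplies C3–C8 with the E alkene; malonate addition to the C8 enal, reduction and lactonisation give the δ-lactone (first ring); the C9 chain and the C1 keto sulfone follow; C2–C3 alkylation closes the nine-membered ring (second ring); the epoxide comes last.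
- Stereochemistry: C8 from the (S)-diarylprolinol silyl ether catalyst; C12 from thermodynamic trans-lactonisation; C9 from kinetic protonation anti to the C8 chain; C4/C5 from peripheral epoxidation of the E ring alkene; both E alkenes from geraniol and a stabilised ylide.

Key step: step 13

Remark: locants follow the target (C1 ring carbon bearing =CH2; C2, C3; C4 epoxide CH; C5 epoxide C–Me; C6, C7; C8 ring-fusion CH; C9 lactone α-carbon; C10 lactone C=O; C11 OCH2; C12 ring-fusion CH). Anions (enolates, alkoxides, carbanions) are not numbered, and compounds 5, 7, 12, 17 and 27 are taken as purchased.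

Step 1
Reactants: 1 geraniol
Product: 2 geranyl 4-methoxybenzyl ether
Conditions: NaH, PMBCl, Bu4NI (cat.), THF/DMF, 0 °C → rt
Reagents that add atoms: 4-methoxybenzyl chloride, COc1ccc(CCl)cc1
Why: Williamson etherification of the primary allylic alkoxide installs a PMB ether that tolerates hydride, amide bases and mild acid and can later be removed oxidatively beside a silyl ether.

Step 2
Reactants: 2 geranyl 4-methoxybenzyl ether
Product: 4 (4E)-6-[(4-methoxybenzyl)oxy]-4-methylhex-4-enal, via terminal epoxide 3 (not isolated)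
Conditions: mCPBA, CH2Cl2, −20 → 0 °C; then H5IO6, THF/H2O, 0 °C
Reagents that add atoms: mCPBA, OOC(=O)c1cccc(Cl)c1
Why: Prilezhaev epoxidation prefers the more electron-rich alkene remote from the allylic ether, and periodic acid cleaves that epoxide through the diol (Malaprade cleavage) to the C8 aldehyde without touching the E alkene.

Step 3
Reactants: 4 (4E)-6-[(4-methoxybenzyl)oxy]-4-methylhex-4-enal; 5 (triphenylphosphoranylidene)acetaldehyde
Product: 6 (2E,6E)-8-[(4-methoxybenzyl)oxy]-6-methylocta-2,6-dienal
Conditions: toluene, 80 °C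
Reagents that add atoms: none
Why: Wittig olefination with the formyl-stabilised ylide gives the E enal by two-carbon homologation.

Step 4
Reactants: 6 (2E,6E)-8-[(4-methoxybenzyl)oxy]-6-methylocta-2,6-dienal; 7 dimethyl malonate
Product: 8 dimethyl 2-[(3R,6E)-8-[(4-methoxybenzyl)oxy]-6-methyl-1-oxooct-6-en-3-yl]propanedioate
Conditions: (S)-α,α-bis[3,5-bis(trifluoromethyl)phenyl]prolinol trimethylsilyl ether (10 mol%), EtOH, 0 °C → rt
Reagents that add atoms: none
Why: Iminium-ion Michael addition of a malonate to an enal (Jørgensen–Hayashi catalysis); the (S)-catalyst shields one face of the s-trans E iminium ion, so the malonate should add to the open face of the β-carbon and set C8 (3R in 8) with high enantioselectivity.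

Step 5
Reactants: 8 Michael adduct
Product: 9 (3R,6E)-3-[bis(methoxycarbonyl)methyl]-8-[(4-methoxybenzyl)oxy]-6-methyloct-6-enoic acid
Conditions: NaClO2, NaH2PO4, 2-methyl-2-butene, t-BuOH/H2O, 0 °C → rt
Reagents that add atoms: sodium chlorite, [Na+].[O-]Cl=O
Why: Pinnick oxidation converts the aldehyde to the acid under buffered conditions that leave the malonate and C8 untouched, with hypochlorite scavenged away from the alkene and the PMB ring.

Step 6
Reactants: 9 malonate acid
Product: 11 (4R,5R)-5-(hydroxymethyl)-4-[(3E)-5-[(4-methoxybenzyl)oxy]-3-methylpent-3-en-1-yl]oxan-2-one (4,5-trans), via dihydroxy acid 10 (not isolated)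
Conditions: LiOMe (1.0 equiv), THF/MeOH; LiBH4, THF, 0 °C → rt; 1 M HCl; then CSA (cat.), CH2Cl2, rt
Reagents that add atoms: none
Why: Lithium borohydride reduces both malonate esters but not the preformed lithium carboxylate, and acid-catalysed lactonisation equilibrates by translactonisation between the two hydroxymethyl arms towards the 4,5-trans (diequatorial) δ-lactone, which sets C12 under thermodynamic control (the minor cis lactone can be re-equilibrated).

Step 7
Reactants: 11 trans hydroxy lactone; 12 tert-butyl(3-iodopropoxy)dimethylsilane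
Product: 14 (3R,4S,5R)-3-[3-(tert-butyldimethylsilyloxy)propyl]-5-(hydroxymethyl)-4-[(3E)-5-[(4-methoxybenzyl)oxy]-3-methylpent-3-en-1-yl]oxan-2-one (3,4-trans), via TMS ether 13 (not isolated)
Conditions: TMSCl, imidazole, CH2Cl2, 0 °C; LDA, THF, −78 °C; 12, DMPU, −78 → −30 °C; aq. citric acid
Reagents that add atoms: none
Why: Alkylation of a δ-lactone lithium enolate with a primary iodide in THF/DMPU, the hydroxyl being masked as a TMS ether so that no alkoxide can translactonise; the iodide should enter anti to the C8 chain, but C9 is reset in step 8.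

Step 8
Reactants: 14 3,4-trans lactone
Product: 15 (3S,4S,5R)-3-[3-(tert-butyldimethylsilyloxy)propyl]-5-(hydroxymethyl)-4-[(3E)-5-[(4-methoxybenzyl)oxy]-3-methylpent-3-en-1-yl]oxan-2-one (3,4-cis, 4,5-trans)
Conditions: LDA (2.3 equiv), THF, −78 → −40 °C; AcOH in THF, −78 °C
Reagents that add atoms: none
Why: Kinetic protonation of the lactone enolate: the C8 chain, held pseudoaxial by A(1,2) strain with the C9 substituent, blocks one face and the C12 hydroxymethyl group on the other face can relay the proton, so hydrogen should arrive anti to the C8 chain and give C9 (S); recovered 14 can be recycled.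

Step 9
Reactants: 15 3,4-cis hydroxy lactone
Product: 16 (3S,4R,5S)-5-[3-(tert-butyldimethylsilyloxy)propyl]-4-[(3E)-5-[(4-methoxybenzyl)oxy]-3-methylpent-3-en-1-yl]-6-oxooxane-3-carboxylic acid
Conditions: TEMPO (cat.), PhI(OAc)2, MeCN/H2O, rt
Reagents that add atoms: water, O
Why: TEMPO/PhI(OAc)2 oxidation takes the primary alcohol through the aldehyde hydrate to the carboxylic acid (C1) under near-neutral conditions that should not epimerise C12 or C9.

Step 10
Reactants: 16 lactone acid; 17 methyl phenyl sulfone
Product: 19 (3S,4S,5S)-3-[3-(tert-butyldimethylsilyloxy)propyl]-4-[(3E)-5-[(4-methoxybenzyl)oxy]-3-methylpent-3-en-1-yl]-5-[(phenylsulfonyl)acetyl]oxan-2-one, via acyl imidazolide 18 (not isolated)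
Conditions: CDI, THF, rt; added to 17/n-BuLi (3.2 equiv of the anion), THF, −78 °C; aq. NH4Cl
Reagents that add atoms: none
Why: C-acylation of lithiated methyl phenyl sulfone by an acyl imidazolide (Claisen-type); the imidazolide is far more electrophilic than the lactone at −78 °C, and the β-keto sulfone is deprotonated at C2 as it forms, which shields C12 and the β-acyloxy ketone from base.

Step 11
Reactants: 19 PMB-protected keto sulfone
Product: 20 (3S,4S,5S)-3-[3-(tert-butyldimethylsilyloxy)propyl]-4-[(3E)-5-hydroxy-3-methylpent-3-en-1-yl]-5-[(phenylsulfonyl)acetyl]oxan-2-one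
Conditions: DDQ, CH2Cl2/pH 7 buffer, 0 °C → rt
Reagents that add atoms: none
Why: Oxidative PMB cleavage with DDQ frees the allylic alcohol without affecting the TBS ether, the lactone or the keto sulfone.

Step 12
Reactants: 20 allylic alcohol
Product: 22 (3S,4S,5S)-3-[3-(tert-butyldimethylsilyloxy)propyl]-4-[(3E)-5-chloro-3-methylpent-3-en-1-yl]-5-[(phenylsulfonyl)acetyl]oxan-2-one, via allylic mesylate 21 (not isolated)
Conditions: MsCl, 2,4,6-collidine, LiCl, DMF, 0 °C
Reagents that add atoms: lithium chloride, [Li+].[Cl-]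
Why: Collington–Meyers chlorination: chloride displaces the mesylate formed in situ in an SN2 step, without allylic transposition or E/Z isomerisation, and collidine is too weak a base to ionise the keto sulfone.

Step 13
Reactants: 22 allylic chloride keto sulfone
Product: 23 (4S,4aS,7E,11aS)-4-[3-(tert-butyldimethylsilyloxy)propyl]-7-methyl-10-(phenylsulfonyl)-1,4,4a,5,6,9,10,11a-octahydrocyclonona[c]pyran-3,11-dione (sulfone carbon = C2, configuration not controlled, drawn arbitrarily)
Conditions: Cs2CO3 (3 equiv), DMF (2 mM, slow addition of 22), 40 °C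
Reagents that add atoms: none
Why: Caesium carbonate deprotonates C2, the only carbon flanked by the ketone and the sulfone (pKa about 12, far below the C9 and C12 hydrogens), and the soft enolate carbon displaces chloride at the primary allylic C3 in an intramolecular SN2 reaction that forms the C2–C3 bond. The closest known reaction type is the intramolecular alkylation of sulfone-stabilised carbanions with allylic halides used to close medium and large carbocycles. The nine-membered ring (C1, C2, C3, C4, C5, C6, C7, C8, C12) closes in a 9-exo-tet mode. The new stereocentre C2 is not controlled (it stays acidic and equilibrates under the base) and is removed in step 14. The step needs C- rather than O-alkylation, SN2 rather than SN2′ attack, cyclisation rather than oligomerisation and no attack on the lactone: the soft carbanion and primary allylic chloride favour C-alkylation, the fully substituted C5 terminus blocks SN2′, high dilution with the large caesium counter-ion favours ring closure, and the stabilised anion is a poor nucleophile for the lactone carbonyl, while C12 stays protected because the product is again held as its C2 enolate. The E geometry of C4=C5 from geraniol is kept because no allyl cation or allyl metal species is formed.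

Step 14
Reactants: 23 bicyclic keto sulfone
Product: 24 (4S,4aS,7E,11aS)-4-[3-(tert-butyldimethylsilyloxy)propyl]-7-methyl-1,4,4a,5,6,9,10,11a-octahydrocyclonona[c]pyran-3,11-dione
Conditions: SmI2 (2.5 equiv), THF/MeOH, −78 °C
Reagents that add atoms: none
Why: Reductive desulfonylation of an α-sulfonyl ketone by SmI2 (electron transfer, loss of sulfinate, protonation of the samarium enolate at C2) removes the sulfone and the C2 centre under non-basic conditions that spare the β-acyloxy ketone and C12.

Step 15
Reactants: 24 bicyclic ketone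
Product: 25 (4S,4aS,7E,11aR)-4-[3-(tert-butyldimethylsilyloxy)propyl]-7-methyl-11-methylidene-4,4a,5,6,9,10,11,11a-octahydro-1H-cyclonona[c]pyran-3-one
Conditions: Zn, CH2Br2, TiCl4, THF/CH2Cl2, 0 °C → rt
Reagents that add atoms: dibromomethane, BrCBr
Why: Takai–Lombardo methylenation converts the ketone to the exocyclic alkene chemoselectively beside the lactone and, being non-basic, should neither epimerise C12 nor eliminate the lactone oxygen.

Step 16
Reactants: 25 silyl ether
Product: 26 (4S,4aS,7E,11aR)-4-(3-hydroxypropyl)-7-methyl-11-methylidene-4,4a,5,6,9,10,11,11a-octahydro-1H-cyclonona[c]pyran-3-one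
Conditions: TBAF, AcOH, THF, 0 °C → rt
Reagents that add atoms: none
Why: Fluoride cleavage of the primary TBS ether, buffered with acetic acid so that the lactone and C9 are not exposed to base.

Step 17
Reactants: 26 primary alcohol; 27 methyl 2-(triphenylphosphoranylidene)propanoate
Product: 29 methyl (2E)-2-methyl-5-[(4S,4aS,7E,11aR)-7-methyl-11-methylidene-3-oxo-4,4a,5,6,9,10,11,11a-octahydro-1H-cyclonona[c]pyran-4-yl]pent-2-enoate, via side-chain aldehyde 28 (not isolated)
Conditions: Dess–Martin periodinane, CH2Cl2, rt; then 27 (3 equiv), rt → 40 °C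
Reagents that add atoms: none
Why: Dess–Martin oxidation followed in the same flask by Wittig olefination with the α-methyl stabilised ylide, which gives the E trisubstituted enoate.

Step 18
Reactants: 29 triene lactone
Product: 30 acalycixeniolide H
Conditions: mCPBA (1.05 equiv), CH2Cl2/aq. phosphate buffer (pH 8), 0 °C
Reagents that add atoms: mCPBA, OOC(=O)c1cccc(Cl)c1
Why: Prilezhaev epoxidation is fastest at the strained, electron-rich E trisubstituted ring alkene (not the methylidene or the enoate), and since only the outer face of the trans alkene is accessible, the peracid should add from the periphery of the preferred ring conformer to give the trans C4–C5 epoxide (4S,5S).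

**Compound list**
1 | geraniol | CC(C)=CCC/C(C)=C/CO | starting material
2 | geranyl 4-methoxybenzyl ether | COc1ccc(COC/C=C(\C)CCC=C(C)C)cc1 | intermediate
3 | 6,7-epoxide of 2 (racemic at the epoxide CH, not isolated) | COc1ccc(COC/C=C(\C)CCC2OC2(C)C)cc1 | intermediate
4 | (4E)-6-[(4-methoxybenzyl)oxy]-4-methylhex-4-enal | COc1ccc(COC/C=C(\C)CCC=O)cc1 | intermediate
5 | (triphenylphosphoranylidene)acetaldehyde | O=CC=P(c1ccccc1)(c1ccccc1)c1ccccc1 | starting material
6 | (2E,6E)-8-[(4-methoxybenzyl)oxy]-6-methylocta-2,6-dienal | COc1ccc(COC/C=C(\C)CC/C=C/C=O)cc1 | intermediate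
7 | dimethyl malonate | COC(=O)CC(=O)OC | starting material
8 | dimethyl 2-[(3R,6E)-8-[(4-methoxybenzyl)oxy]-6-methyl-1-oxooct-6-en-3-yl]propanedioate | COc1ccc(COC/C=C(\C)CC[C@@H](C(C(=O)OC)C(=O)OC)CC=O)cc1 | intermediate
9 | (3R,6E)-3-[bis(methoxycarbonyl)methyl]-8-[(4-methoxybenzyl)oxy]-6-methyloct-6-enoic acid | COc1ccc(COC/C=C(\C)CC[C@@H](C(C(=O)OC)C(=O)OC)CC(=O)O)cc1 | intermediate
10 | (3R,6E)-3-(1,3-dihydroxypropan-2-yl)-8-[(4-methoxybenzyl)oxy]-6-methyloct-6-enoic acid (not isolated) | COc1ccc(COC/C=C(\C)CC[C@@H](C(CO)CO)CC(=O)O)cc1 | intermediate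
11 | (4R,5R)-5-(hydroxymethyl)-4-[(3E)-5-[(4-methoxybenzyl)oxy]-3-methylpent-3-en-1-yl]oxan-2-one | COc1ccc(COC/C=C(\C)CC[C@@H]2CC(=O)OC[C@H]2CO)cc1 | intermediate
12 | tert-butyl(3-iodopropoxy)dimethylsilane | CC(C)(C)[Si](C)(C)OCCCI | starting material
13 | (4R,5S)-4-[(3E)-5-[(4-methoxybenzyl)oxy]-3-methylpent-3-en-1-yl]-5-[(trimethylsilyloxy)methyl]oxan-2-one (not isolated) | COc1ccc(COC/C=C(\C)CC[C@@H]2CC(=O)OC[C@H]2CO[Si](C)(C)C)cc1 | intermediate
14 | (3R,4S,5R)-3-[3-(tert-butyldimethylsilyloxy)propyl]-5-(hydroxymethyl)-4-[(3E)-5-[(4-methoxybenzyl)oxy]-3-methylpent-3-en-1-yl]oxan-2-one | COc1ccc(COC/C=C(\C)CC[C@@H]2[C@@H](CCCO[Si](C)(C)C(C)(C)C)C(=O)OC[C@H]2CO)cc1 | intermediate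
15 | (3S,4S,5R)-3-[3-(tert-butyldimethylsilyloxy)propyl]-5-(hydroxymethyl)-4-[(3E)-5-[(4-methoxybenzyl)oxy]-3-methylpent-3-en-1-yl]oxan-2-one | COc1ccc(COC/C=C(\C)CC[C@@H]2[C@H](CCCO[Si](C)(C)C(C)(C)C)C(=O)OC[C@H]2CO)cc1 | intermediate
16 | (3S,4R,5S)-5-[3-(tert-butyldimethylsilyloxy)propyl]-4-[(3E)-5-[(4-methoxybenzyl)oxy]-3-methylpent-3-en-1-yl]-6-oxooxane-3-carboxylic acid | COc1ccc(COC/C=C(\C)CC[C@@H]2[C@H](CCCO[Si](C)(C)C(C)(C)C)C(=O)OC[C@H]2C(=O)O)cc1 | intermediate
17 | methyl phenyl sulfone | CS(=O)(=O)c1ccccc1 | starting material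
18 | (3S,4S,5S)-3-[3-(tert-butyldimethylsilyloxy)propyl]-5-(imidazole-1-carbonyl)-4-[(3E)-5-[(4-methoxybenzyl)oxy]-3-methylpent-3-en-1-yl]oxan-2-one (not isolated) | COc1ccc(COC/C=C(\C)CC[C@@H]2[C@H](CCCO[Si](C)(C)C(C)(C)C)C(=O)OC[C@H]2C(=O)n3ccnc3)cc1 | intermediate
19 | (3S,4S,5S)-3-[3-(tert-butyldimethylsilyloxy)propyl]-4-[(3E)-5-[(4-methoxybenzyl)oxy]-3-methylpent-3-en-1-yl]-5-[(phenylsulfonyl)acetyl]oxan-2-one | COc1ccc(COC/C=C(\C)CC[C@@H]2[C@H](CCCO[Si](C)(C)C(C)(C)C)C(=O)OC[C@H]2C(=O)CS(=O)(=O)c3ccccc3)cc1 | intermediate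
20 | (3S,4S,5S)-3-[3-(tert-butyldimethylsilyloxy)propyl]-4-[(3E)-5-hydroxy-3-methylpent-3-en-1-yl]-5-[(phenylsulfonyl)acetyl]oxan-2-one | OC/C=C(\C)CC[C@@H]1[C@H](CCCO[Si](C)(C)C(C)(C)C)C(=O)OC[C@H]1C(=O)CS(=O)(=O)c1ccccc1 | intermediate
21 | allylic methanesulfonate of 20 (not isolated) | CS(=O)(=O)OC/C=C(\C)CC[C@@H]1[C@H](CCCO[Si](C)(C)C(C)(C)C)C(=O)OC[C@H]1C(=O)CS(=O)(=O)c1ccccc1 | intermediate
22 | (3S,4S,5S)-3-[3-(tert-butyldimethylsilyloxy)propyl]-4-[(3E)-5-chloro-3-methylpent-3-en-1-yl]-5-[(phenylsulfonyl)acetyl]oxan-2-one | ClC/C=C(\C)CC[C@@H]1[C@H](CCCO[Si](C)(C)C(C)(C)C)C(=O)OC[C@H]1C(=O)CS(=O)(=O)c1ccccc1 | intermediate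
23 | (4S,4aS,7E,11aS)-4-[3-(tert-butyldimethylsilyloxy)propyl]-7-methyl-10-(phenylsulfonyl)-1,4,4a,5,6,9,10,11a-octahydrocyclonona[c]pyran-3,11-dione (C10 of this name = C2, drawn arbitrarily) | O=C1[C@@H](S(=O)(=O)c3ccccc3)C/C=C(\C)CC[C@@H]2[C@H](CCCO[Si](C)(C)C(C)(C)C)C(=O)OC[C@@H]12 | intermediate
24 | (4S,4aS,7E,11aS)-4-[3-(tert-butyldimethylsilyloxy)propyl]-7-methyl-1,4,4a,5,6,9,10,11a-octahydrocyclonona[c]pyran-3,11-dione | O=C1CC/C=C(\C)CC[C@@H]2[C@H](CCCO[Si](C)(C)C(C)(C)C)C(=O)OC[C@@H]12 | intermediate
25 | (4S,4aS,7E,11aR)-4-[3-(tert-butyldimethylsilyloxy)propyl]-7-methyl-11-methylidene-4,4a,5,6,9,10,11,11a-octahydro-1H-cyclonona[c]pyran-3-one | C=C1CC/C=C(\C)CC[C@@H]2[C@H](CCCO[Si](C)(C)C(C)(C)C)C(=O)OC[C@@H]12 | intermediate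
26 | (4S,4aS,7E,11aR)-4-(3-hydroxypropyl)-7-methyl-11-methylidene-4,4a,5,6,9,10,11,11a-octahydro-1H-cyclonona[c]pyran-3-one | C=C1CC/C=C(\C)CC[C@@H]2[C@H](CCCO)C(=O)OC[C@@H]12 | intermediate
27 | methyl 2-(triphenylphosphoranylidene)propanoate | COC(=O)C(C)=P(c1ccccc1)(c1ccccc1)c1ccccc1 | starting material
28 | 3-[(4S,4aS,7E,11aR)-7-methyl-11-methylidene-3-oxo-4,4a,5,6,9,10,11,11a-octahydro-1H-cyclonona[c]pyran-4-yl]propanal (not isolated) | C=C1CC/C=C(\C)CC[C@@H]2[C@H](CCC=O)C(=O)OC[C@@H]12 | intermediate
29 | methyl (2E)-2-methyl-5-[(4S,4aS,7E,11aR)-7-methyl-11-methylidene-3-oxo-4,4a,5,6,9,10,11,11a-octahydro-1H-cyclonona[c]pyran-4-yl]pent-2-enoate | C=C1CC/C=C(\C)CC[C@@H]2[C@H](CC/C=C(\C)C(=O)OC)C(=O)OC[C@@H]12 | intermediate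
30 | acalycixeniolide H (the 4S,5S epoxide of 29 at C4–C5) | C=C1CC[C@@H]2O[C@@]2(C)CC[C@@H]2[C@H](CC/C=C(\C)C(=O)OC)C(=O)OC[C@@H]12 | target

**Count and risks**
Total step count: 18. Longest linear sequence: 18 steps (1 → 30).

Steps most likely to fail:

1. Step 13. The carbanion may react between molecules (oligomers), attack the lactone carbonyl, or close the strained E-cyclononene too slowly. Fallback: starting from 20, methyl chloroformate and pyridine would give the allylic methyl carbonate F1. Pd(0) (Pd2(dba)3, dppe, THF, high dilution, 60 °C) would ionise it to the π-allyl complex, the released methoxide would deprotonate C2, and attack at the less hindered C3 terminus would close the same C2–C3 bond (Tsuji–Trost macrocyclisation) under neutral conditions. This returns to the route at 23.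

2. Step 8. Protonation of the C9 enolate may show poor facial selectivity, or the alkoxide may scramble C12 by translactonisation before the quench. Fallback: starting from 14, the dianion (LDA) would be trapped with PhSeBr to give the α-phenylselanyl lactone F2. Homolysis with (Me3Si)3SiH and Et3B/air at −78 °C would give the planar C9 radical, which should take hydrogen from the bulky silane on the face anti to the C8 chain (radical hydrogen-atom transfer in place of ionic protonation). This returns to the route at 15.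

3. Step 18. The peracid may attack the ring alkene from the wrong face if another ring conformer reacts, or may over-oxidise the methylidene. Fallback: starting from 29, a Shi epoxidation (fructose-derived ketone of the enantiomeric series matched to the required face, Oxone, buffered MeCN/dimethoxymethane–water, 0 °C) would replace substrate control by a chiral dioxirane. It leads directly to 30 and makes no new compound.

Further compounds
F1 | step 13 | (2E)-5-[(3S,4S,5S)-3-[3-(tert-butyldimethylsilyloxy)propyl]-2-oxo-5-[(phenylsulfonyl)acetyl]oxan-4-yl]-3-methylpent-2-en-1-yl methyl carbonate | COC(=O)OC/C=C(\C)CC[C@@H]1[C@H](CCCO[Si](C)(C)C(C)(C)C)C(=O)OC[C@H]1C(=O)CS(=O)(=O)c1ccccc1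
F2 | step 8 | (4S,5R)-3-[3-(tert-butyldimethylsilyloxy)propyl]-5-(hydroxymethyl)-4-[(3E)-5-[(4-methoxybenzyl)oxy]-3-methylpent-3-en-1-yl]-3-(phenylselanyl)oxan-2-one (C3 not defined) | COc1ccc(COC/C=C(\C)CC[C@@H]2C(CCCO[Si](C)(C)C(C)(C)C)([Se]c3ccccc3)C(=O)OC[C@H]2CO)cc1
F0 | step 18 | none | none
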